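**Assumption:** the target SMILES has no stereocentre and no stereodescriptor, so the compound is treated as achiral; "single enantiomer" then means the single constitution and tautomer drawn.

**Retrosynthetic overview**
1. Last bond made: the quinone C3–OH bond, by C–H hydroxylation of the 2,5-bis(indolyl)-6-prenyl-1,4-benzoquinone with trimethylamine N-oxide as oxygen-atom donor (proposed new reaction).
2. That quinone comes from indole plus the 2-(tert-prenylindolyl)-6-prenyl-1,4-benzoquinone (conjugate addition, then reoxidation).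
3. The prenyl group comes from a prenylstannane added to the 2-(tert-prenylindolyl)-1,4-benzoquinone.
4. That quinone comes from 1,4-benzoquinone and 2-(2-methylbut-3-en-2-yl)indole, itself made from indole and 3-methylbuta-1,2-diene by reverse prenylation.
5. No ring is built: the benzoquinone and both indole rings are bought intact and joined in the order indole A–quinone, prenyl, indole B, hydroxyl.

Quinone locants used throughout: C1 (C=O), C2 (bears the 2-(2-methylbut-3-en-2-yl)indol-3-yl group), C3, C4 (C=O), C5, C6.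

**Step 1**
Reactants: 1 1H-indole; 2 3-methylbuta-1,2-diene
Product: 5 2-(2-methylbut-3-en-2-yl)-1H-indole, via B-prenyl-9-BBN 3 (not isolated), via 3-chloroindole 4 (not isolated)
Conditions: 9-BBN, 2, THF, 0 °C to rt (gives 3); separately 1, tBuOCl, Et3N, THF, −78 °C (gives 4); then add 3, −78 °C to rt; aq. NaHCO3
Reagents that add atoms: none
Why: Danishefsky-type reverse prenylation: allene hydroboration gives allylborane 3, and 4, reacting through its 3H tautomer, takes the allyl group at C2 with allylic transposition in a cyclic N–B-bound transition state, then loses HCl to re-aromatise; no stereocentre is formed.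

**Step 2**
Reactants: 5 2-(2-methylbut-3-en-2-yl)-1H-indole; 6 1,4-benzoquinone
Product: 8 2-[2-(2-methylbut-3-en-2-yl)-1H-indol-3-yl]cyclohexa-2,5-diene-1,4-dione, via indolylhydroquinone 7 (not isolated)
Conditions: 6 (2.5 equiv), AcOH, THF, rt, slow addition of 5
Reagents that add atoms: none
Why: Acid-promoted Friedel–Crafts-type conjugate addition of indole C3 (C2 is blocked) to the quinone gives 7, which the excess, higher-potential quinone 6 oxidises in situ; slow addition into excess 6 suppresses double addition.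

**Step 3**
Reactants: 8 2-[2-(2-methylbut-3-en-2-yl)-1H-indol-3-yl]cyclohexa-2,5-diene-1,4-dione; 9 tributyl(3-methylbut-2-en-1-yl)stannane
Product: 11 2-[2-(2-methylbut-3-en-2-yl)-1H-indol-3-yl]-6-(3-methylbut-2-en-1-yl)cyclohexa-2,5-diene-1,4-dione, via prenylhydroquinone 10 (not isolated)
Conditions: 9 (1.3 equiv), BF3·OEt2 (2 equiv), CH2Cl2, −78 °C; aq. KF; then Ag2O, Et2O, rt
Reagents that add atoms: none
Why: Naruta-type Lewis-acid-promoted allylation of a quinone with an allylstannane: BF3 binds the unhindered, more basic vinylogous-amide carbonyl C4=O (C1=O is screened by the tert-alkylindolyl group), the stannane attacks there through its γ-carbon and the allyl unit moves by [3,3] shift to C6 (C2 is blocked), giving the linear prenyl group; Ag2O reoxidises 10.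

**Step 4**
Reactants: 11 2-[2-(2-methylbut-3-en-2-yl)-1H-indol-3-yl]-6-(3-methylbut-2-en-1-yl)cyclohexa-2,5-diene-1,4-dione; 1 1H-indole
Product: 13 5-(1H-indol-3-yl)-2-[2-(2-methylbut-3-en-2-yl)-1H-indol-3-yl]-6-(3-methylbut-2-en-1-yl)cyclohexa-2,5-diene-1,4-dione, via bis(indolyl)hydroquinone 12 (not isolated)
Conditions: 1 (1.3 equiv), Bi(OTf)3 (10 mol%), MeCN, rt; then Ag2O, rt (cycle repeated once)
Reagents that add atoms: none
Why: Lewis-acid-catalysed Friedel–Crafts conjugate addition of indole C3: of the two free ring carbons, C3 is the electron-rich α-carbon of the vinylogous amide and lies beside the bulky aryl group, so attack goes to C5 (the usual 2,5-orientation of donor-substituted quinones); Ag2O reoxidises 12 without touching the prenyl groups.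

**Step 5**
Reactants: 13 5-(1H-indol-3-yl)-2-[2-(2-methylbut-3-en-2-yl)-1H-indol-3-yl]-6-(3-methylbut-2-en-1-yl)cyclohexa-2,5-diene-1,4-dione
Product: 15 3-hydroxy-5-(1H-indol-3-yl)-2-[2-(2-methylbut-3-en-2-yl)-1H-indol-3-yl]-6-(3-methylbut-2-en-1-yl)cyclohexa-2,5-diene-1,4-dione (CNP0134649.0), via ammoniooxy enolate 14 (not isolated)
Conditions: anhydrous Me3NO (3 equiv), 4 Å MS, MeCN, 50 °C, N2; 1 M HCl work-up
Reagents that add atoms: trimethylamine N-oxide, C[N+](C)(C)[O-]
Why: Proposed new method: quinone C–H hydroxylation by oxygen-atom transfer from an amine N-oxide; the N-oxide oxygen adds (oxa-Michael) to C3, the only ring carbon that still carries hydrogen, to give 14, whose C3–H is now α to the C4 ketone and is removed by Me3NO or Me3N with heterolysis of the weak N–O bond (E1cB), expelling trimethylamine and giving the hydroxyquinone anion directly, so no external oxidant is needed and the deactivated anion does not react further; closest known reaction types are the Ganem/Kornblum oxidation (alkoxyammonium to carbonyl) and Weitz–Scheffer nucleophilic oxygenation of quinones followed by epoxide-to-hydroxyquinone isomerisation.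

**Compound list**
1 | 1H-indole | c1ccc2[nH]ccc2c1 | starting material
2 | 3-methylbuta-1,2-diene | CC(C)=C=C | starting material
3 | 9-(3-methylbut-2-en-1-yl)-9-borabicyclo[3.3.1]nonane (B-prenyl-9-BBN) | CC(C)=CCB1C2CCCC1CCC2 | intermediate
4 | 3-chloro-1H-indole | Clc1c[nH]c2ccccc12 | intermediate
5 | 2-(2-methylbut-3-en-2-yl)-1H-indole | C=CC(C)(C)c1cc2ccccc2[nH]1 | intermediate
6 | 1,4-benzoquinone | O=C1C=CC(=O)C=C1 | starting material
7 | 2-[2-(2-methylbut-3-en-2-yl)-1H-indol-3-yl]benzene-1,4-diol | C=CC(C)(C)c1[nH]c2ccccc2c1-c1cc(O)ccc1O | intermediate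
8 | 2-[2-(2-methylbut-3-en-2-yl)-1H-indol-3-yl]cyclohexa-2,5-diene-1,4-dione | C=CC(C)(C)c1[nH]c2ccccc2c1C1=CC(=O)C=CC1=O | intermediate
9 | tributyl(3-methylbut-2-en-1-yl)stannane | CCCC[Sn](CCCC)(CCCC)CC=C(C)C | starting material
10 | 2-[2-(2-methylbut-3-en-2-yl)-1H-indol-3-yl]-6-(3-methylbut-2-en-1-yl)benzene-1,4-diol | C=CC(C)(C)c1[nH]c2ccccc2c1-c1cc(O)cc(CC=C(C)C)c1O | intermediate
11 | 2-[2-(2-methylbut-3-en-2-yl)-1H-indol-3-yl]-6-(3-methylbut-2-en-1-yl)cyclohexa-2,5-diene-1,4-dione | C=CC(C)(C)c1[nH]c2ccccc2c1C1=CC(=O)C=C(CC=C(C)C)C1=O | intermediate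
12 | 5-(1H-indol-3-yl)-2-[2-(2-methylbut-3-en-2-yl)-1H-indol-3-yl]-6-(3-methylbut-2-en-1-yl)benzene-1,4-diol | C=CC(C)(C)c1[nH]c2ccccc2c1-c1cc(O)c(-c2c[nH]c3ccccc23)c(CC=C(C)C)c1O | intermediate
13 | 5-(1H-indol-3-yl)-2-[2-(2-methylbut-3-en-2-yl)-1H-indol-3-yl]-6-(3-methylbut-2-en-1-yl)cyclohexa-2,5-diene-1,4-dione | C=CC(C)(C)c1[nH]c2ccccc2c1C1=CC(=O)C(c2c[nH]c3ccccc23)=C(CC=C(C)C)C1=O | intermediate
14 | C3 trimethylammoniooxy adduct of 13 as its C1 enolate (zwitterion, racemic at C3) | C=CC(C)(C)c1[nH]c2ccccc2c1C1=C([O-])C(CC=C(C)C)=C(c2c[nH]c3ccccc23)C(=O)C1O[N+](C)(C)C | intermediate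
15 | 3-hydroxy-5-(1H-indol-3-yl)-2-[2-(2-methylbut-3-en-2-yl)-1H-indol-3-yl]-6-(3-methylbut-2-en-1-yl)cyclohexa-2,5-diene-1,4-dione | C=CC(C)(C)c1[nH]c2ccccc2c1C1=C(O)C(=O)C(c2c[nH]c3ccccc23)=C(CC=C(C)C)C1=O | target

**Totals**
Total step count: 5. Longest linear sequence: 5 steps (1 → 5 → 8 → 11 → 13 → 15).

**Three steps most likely to fail**

Step 5 (the proposed new hydroxylation). The oxa-Michael addition at the hindered, fairly electron-rich C3 may be too slow for the weakly nucleophilic N-oxide. The fallback sets out from 13 and comes back at 15 using known chemistry. Weitz–Scheffer epoxidation with tBuOOH/DBU in THF at 0 °C (hydroperoxide attacks C3 and closes onto C2) gives the racemic cis epoxide 1-[2-(2-methylbut-3-en-2-yl)-1H-indol-3-yl]-4-(1H-indol-3-yl)-3-(3-methylbut-2-en-1-yl)-7-oxabicyclo[4.1.0]hept-3-ene-2,5-dione F4. This is isomerised with K2CO3 in MeOH at rt (or on silica gel) to 15, the classical epoxyquinone-to-hydroxyquinone rearrangement.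

Step 3 (prenylation of 8). The risks are attack at C5 instead of C6, and acid damage from BF3 to the tert-prenyl group or to the ortho-prenyl hydroquinone (chroman formation). The fallback sets out from 8 and comes back at 10; it separates the two events under Lewis-acid-free conditions. Prenyl bromide and In powder in DMF at rt (Barbier allylindium addition) attack the unhindered C4 carbonyl through the γ-carbon to give the racemic quinol 4-hydroxy-4-(2-methylbut-3-en-2-yl)-2-[2-(2-methylbut-3-en-2-yl)-1H-indol-3-yl]cyclohexa-2,5-dien-1-one F1, which is isolated. Heating F1 in toluene at 80–110 °C brings about the [3,3] shift to C6 and tautomerisation to 10, which Ag2O oxidises to 11 as in the main route.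

Step 4 (indole addition to 11). The risks are sluggish attack at C5 next to the prenyl group, redox exchange between 12 and 11, and acid-catalysed chroman closure of the ortho-prenyl hydroquinones. The fallback sets out from 8 and comes back at 12; it exchanges the order of the two C–C bond formations. Indole 1 adds to the unhindered C5 of 8 (Bi(OTf)3, MeCN, rt) to give 2-(1H-indol-3-yl)-5-[2-(2-methylbut-3-en-2-yl)-1H-indol-3-yl]benzene-1,4-diol F2. Ag2O oxidises F2 to 2-(1H-indol-3-yl)-5-[2-(2-methylbut-3-en-2-yl)-1H-indol-3-yl]cyclohexa-2,5-diene-1,4-dione F3. Stannane 9 with BF3·OEt2 in CH2Cl2 at −78 °C then prenylates F3 at the ring carbon next to the smaller indolyl group (the other free carbon is screened by the tert-alkylindolyl group) to give 12, and Ag2O gives 13.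

**Further compounds**
F1 | step 3 | 4-hydroxy-4-(2-methylbut-3-en-2-yl)-2-[2-(2-methylbut-3-en-2-yl)-1H-indol-3-yl]cyclohexa-2,5-dien-1-one (racemic) | C=CC(C)(C)c1[nH]c2ccccc2c1C1=CC(O)(C(C)(C)C=C)C=CC1=O
F2 | step 4 | 2-(1H-indol-3-yl)-5-[2-(2-methylbut-3-en-2-yl)-1H-indol-3-yl]benzene-1,4-diol | C=CC(C)(C)c1[nH]c2ccccc2c1-c1cc(O)c(-c2c[nH]c3ccccc23)cc1O
F3 | step 4 | 2-(1H-indol-3-yl)-5-[2-(2-methylbut-3-en-2-yl)-1H-indol-3-yl]cyclohexa-2,5-diene-1,4-dione | C=CC(C)(C)c1[nH]c2ccccc2c1C1=CC(=O)C(c2c[nH]c3ccccc23)=CC1=O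
F4 | step 5 | 1-[2-(2-methylbut-3-en-2-yl)-1H-indol-3-yl]-4-(1H-indol-3-yl)-3-(3-methylbut-2-en-1-yl)-7-oxabicyclo[4.1.0]hept-3-ene-2,5-dione (racemic cis epoxide) | C=CC(C)(C)c1[nH]c2ccccc2c1C12OC1C(=O)C(c1c[nH]c3ccccc13)=C(CC=C(C)C)C2=O
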